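**Strategy.** Ring B is taken back from a benzene to a cyclopentene: the 2-bromophenyl ether is disconnected to an aryl cyclopent-1-enyl ether plus one C–Br unit. The feature used is that the brominated carbon C2' lies between the oxygen-bearing C1' and C3' of ring B, where a carbene carbon inserted into an enol ether double bond ends up. In one operation the key step adds dibromocarbene across that double bond (bonds C1'–C2' and C2'–C3') and lets the dibromocyclopropane open, enlarging the five-membered ring to the six-membered carbocycle with bromine already on C2'. Its precursor is the fully brominated, O-methylated ring A carrying the cyclopentenyl enol ether on the second oxygen; dehydrogenation and demethylation finish.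

Key step: step 3

Remark: 3-bromo-2-methoxyphenol is taken as a catalogue compound; intermediates 6 and 7 are racemic, and every isolated compound and the target are achiral.

**Step 1**
Reactants: 1 3-bromo-2-methoxyphenol
Product: 2 3,4,6-tribromo-2-methoxyphenol
Conditions: Br2 (2.05 equiv), CH2Cl2–AcOH, 0 °C to rt; aq Na2S2O3 quench
Reagents that add atoms: bromine, BrBr
Why: Electrophilic aromatic bromination is directed by the free hydroxyl group to its para (C4) and open ortho (C6) positions, whereas C5 is activated only by a methoxy group twisted out of conjugation by two ortho neighbours, so two equivalents should stop at the tribromide.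

**Step 2**
Reactants: 2 3,4,6-tribromo-2-methoxyphenol; 3 cyclopent-1-en-1-ylboronic acid
Product: 4 1,2,5-tribromo-4-(cyclopent-1-en-1-yloxy)-3-methoxybenzene
Conditions: 3 (2.5 equiv), Cu(OAc)2 (2 equiv), pyridine, 4 Å MS, CH2Cl2, dry air, rt; chromatography on Et3N-deactivated silica
Reagents that add atoms: cyclopent-1-en-1-ylboronic acid (3), OB(O)C1=CCCC1
Why: Chan–Lam oxidative C–O coupling of a phenol with an alkenylboronic acid, mediated by divalent copper at room temperature, should form the aryl enol ether while leaving the three aryl bromides alone, which a zerovalent palladium catalyst or a hot Ullmann-type coupling would endanger.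

**Step 3**
Reactants: 4 1,2,5-tribromo-4-(cyclopent-1-en-1-yloxy)-3-methoxybenzene; 5 bromoform
Product: 8 1,2,5-tribromo-4-[(2-bromocyclohexa-1,3-dien-1-yl)oxy]-3-methoxybenzene, via gem-dibromocyclopropane 6 (not isolated), via allylic dibromide 7 (not isolated)
Conditions: CHBr3 (1.5 equiv, slow addition), KOtBu (1.6 equiv), pentane, −20 °C to rt; then KOtBu (1.5 equiv), THF, rt to 40 °C; non-acidic work-up, basic alumina
Reagents that add atoms: bromoform (5), BrC(Br)Br
Why: KOtBu removes HBr from bromoform by α-elimination and the singlet dibromocarbene adds in a concerted (2+1) cycloaddition to the enol ether C=C of 4, forming C1'–C2' and C2'–C3' in cyclopropane 6. The six-membered ring is then closed by ring enlargement, not by cyclisation: the donor oxygen on the fusion carbon assists loss of the endo bromide with disrotatory two-electron electrocyclic opening of the fusion bond (cyclopropyl-to-allyl rearrangement) to an oxygen-stabilised 2-bromoallyl cation. Bromide return should give allylic dibromide 7, and the second charge of tert-butoxide removes HBr by E2 elimination to the conjugated dienol ether 8. The closest known reaction type is the dihalocarbene one-carbon ring expansion of cyclic enol ethers, silyl enol ethers and indenes to 2-halocycloalkene derivatives. No stereocentre remains in 8 (those of 6 and 7 are transient and racemic), and the bromine must sit between C1' and C3' because the carbene carbon is the one inserted. The selectivities needed are attack of the electrophilic carbene on the only nucleophilic alkene, secured by the enol ether oxygen, and proton loss in place of hydrolysis of the cation, secured by strictly anhydrous alkoxide conditions; the aryl bromides of ring A should be inert, and a regioisomeric 1,3-diene from the other direction of proton loss would converge on the same arene in step 4.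

**Step 4**
Reactants: 8 1,2,5-tribromo-4-[(2-bromocyclohexa-1,3-dien-1-yl)oxy]-3-methoxybenzene
Product: 9 1,2,5-tribromo-4-(2-bromophenoxy)-3-methoxybenzene
Conditions: DDQ (1.2 equiv), dry toluene, rt to 60 °C
Reagents that add atoms: none
Why: Dehydrogenative aromatisation of a cyclohexa-1,3-diene by DDQ (hydride abstraction from the allylic CH2 to an oxygen-stabilised cyclohexadienyl cation, then proton loss) is driven by formation of the benzene ring and should not affect aryl bromides or the methyl ether.

**Step 5**
Reactants: 9 1,2,5-tribromo-4-(2-bromophenoxy)-3-methoxybenzene
Product: 10 2,3,5-tribromo-6-(2-bromophenoxy)phenol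
Conditions: BBr3 (3 equiv), CH2Cl2, −78 °C to rt; then H2O
Reagents that add atoms: none
Why: Lewis-acid O-demethylation with BBr3 proceeds by bromide attack on the methyl group of the boron-complexed ether oxygen, while the diaryl ether, which offers no sp3 carbon for substitution, and the aryl bromides should remain untouched.

**Compound list**
1 | 3-bromo-2-methoxyphenol | COc1c(O)cccc1Br | starting material
2 | 3,4,6-tribromo-2-methoxyphenol | COc1c(O)c(Br)cc(Br)c1Br | intermediate
3 | cyclopent-1-en-1-ylboronic acid | OB(O)C1=CCCC1 | starting material
4 | 1,2,5-tribromo-4-(cyclopent-1-en-1-yloxy)-3-methoxybenzene | COc1c(Br)c(Br)cc(Br)c1OC1=CCCC1 | intermediate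
5 | bromoform | BrC(Br)Br | starting material
6 | 1,2,5-tribromo-4-[(6,6-dibromobicyclo[3.1.0]hexan-1-yl)oxy]-3-methoxybenzene (cis-fused, racemic, one enantiomer drawn; not isolated) | COc1c(Br)c(Br)cc(Br)c1O[C@]12CCC[C@H]1C2(Br)Br | intermediate
7 | rac-1,2,5-tribromo-4-[(2,3-dibromocyclohex-1-en-1-yl)oxy]-3-methoxybenzene (not isolated) | COc1c(Br)c(Br)cc(Br)c1OC1=C(Br)C(Br)CCC1 | intermediate
8 | 1,2,5-tribromo-4-[(2-bromocyclohexa-1,3-dien-1-yl)oxy]-3-methoxybenzene | COc1c(Br)c(Br)cc(Br)c1OC1=C(Br)C=CCC1 | intermediate
9 | 1,2,5-tribromo-4-(2-bromophenoxy)-3-methoxybenzene | COc1c(Br)c(Br)cc(Br)c1Oc1ccccc1Br | intermediate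
10 | 2,3,5-tribromo-6-(2-bromophenoxy)phenol | Oc1c(Br)c(Br)cc(Br)c1Oc1ccccc1Br | target

**Totals.** Total step count: 5. Longest linear sequence: 5 steps (1 → 2 → 4 → 8 → 9 → 10).

**Steps most likely to fail**

Step 3. The carbene may add sluggishly to an enol ether whose oxygen lone pair is drawn into the electron-poor ring A. The ring-opened cation may also be intercepted by tert-butoxide or trace water, with loss of the C–O bond to ring A. The fallback gives up the ring expansion and attaches ring B intact, setting out from phenol 2. 1-Bromo-2-iodobenzene is oxidised with mCPBA and TsOH·H2O in MeCN and the hypervalent iodine species is trapped with 1,3,5-trimethoxybenzene to give (2-bromophenyl)(2,4,6-trimethoxyphenyl)iodonium tosylate F1. The potassium phenoxide of 2 (KOtBu, THF, rt to 40 °C) is then O-arylated by F1 without a metal, the electron-rich trimethoxyphenyl group staying on iodine. This should give 9 directly, so the route is rejoined at compound 9 before step 5 and steps 2 to 4 are bypassed.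

Step 2. Coupling at the doubly ortho-flanked, weakly nucleophilic phenoxide may be slow while the alkenylboronic acid is consumed by protodeboronation and oxidative homocoupling. The fallback sets out from 2. A Mitsunobu reaction with cyclopent-2-en-1-ol (PPh3, DIAD, THF, 0 °C to rt) should give rac-1,2,5-tribromo-4-(cyclopent-2-en-1-yloxy)-3-methoxybenzene F2. Catalytic RuHCl(CO)(PPh3)3 in toluene at 80 °C would then move the double bond into conjugation with oxygen by hydrometalation and β-hydride elimination, returning to the route at compound 4.

Step 4. Hydride transfer may be outrun by hydrolysis of the acid-sensitive dienol ether by the acidic hydroquinone, or by Diels–Alder capture of the diene by the quinone. The fallback sets out from 8. Wohl–Ziegler allylic bromination (NBS, cat. AIBN, PhCF3, 80 °C) should give rac-1,2,5-tribromo-4-[(2,5-dibromocyclohexa-1,3-dien-1-yl)oxy]-3-methoxybenzene F3, which is not isolated. It should lose HBr on addition of Et3N, driven by aromatisation, returning to the route at compound 9.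

**Further compounds**
F1 | step 3 | (2-bromophenyl)(2,4,6-trimethoxyphenyl)iodonium 4-methylbenzenesulfonate | COc1cc(OC)c([I+]c2ccccc2Br)c(OC)c1.Cc1ccc(cc1)S(=O)(=O)[O-]
F2 | step 2 | rac-1,2,5-tribromo-4-(cyclopent-2-en-1-yloxy)-3-methoxybenzene | COc1c(Br)c(Br)cc(Br)c1OC1C=CCC1
F3 | step 4 | rac-1,2,5-tribromo-4-[(2,5-dibromocyclohexa-1,3-dien-1-yl)oxy]-3-methoxybenzene | COc1c(Br)c(Br)cc(Br)c1OC1=C(Br)C=CC(Br)C1
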